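## Remarks on the chemistry

- Assumption: 2,3,4-trihydroxybenzaldehyde (formylated pyrogallol) is a purchasable compound and serves as the entry to ring B.
- Check of the structures: the (3S) centre of the target and the (3S,4R) centres of the rearrangement substrate describe the same arrangement at C3, and (3S,4R) is the 3,4-trans isomer that a syn aldol gives after ring closure. No structure needed correction. One point has to be made explicit: this series requires the (R)-configured 4-benzyl-1,3-oxazolidin-2-one; the (S)-auxiliary would lead to the 3R series.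
- Design change to the rearrangement substrate: the C4 hydroxyl carries no silyl group of its own. The silylating agent that the rearrangement needs anyway masks it in the flask. This removes one protection step and one selective desilylation at a benzylic carbon flanked by ortho and para oxygen donors.
- The 2',3'-O-di-tert-butylsilylene and the 7-O-triisopropylsilyl group are kept. The five-membered silylene holds silicon in the ring plane on the far side of O3', so it cannot shift to the O4' phenoxide during methylation.

## Structural features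

The target is an isoflavanone: a benzopyran-4-one (ring A fused to the pyranone ring C, O1–C2H2–C3H–C4=O) that carries ring B on C3 and a free hydroxyl on C7. Ring B is a pentasubstituted benzene: C1' is bonded to C3, C2' and C3' carry a free catechol, C4' a methoxy group, C5' the 2-methylbut-3-en-2-yl (1,1-dimethylallyl) group, and only C6' carries hydrogen. The single stereocentre, C3 (S), has no stereogenic neighbour; it is benzylic and α to the C4 carbonyl, so it epimerises by enolisation under base, heat or prolonged acid. Fragile groups are the oxidation-prone catechol, the 2'-hydroxyl that can cyclodehydrate onto the C4 ketone under acid, the terminal alkene (no hydrogenation, no strong acid) and C3 itself. The real difficulty is to place a quaternary benzylic carbon on the most crowded position of ring B and to tell three adjacent ring B oxygens apart, while C3 is kept out of reach of enolisation until the last two steps. The key step uses the fact that C5' is ortho to O4', that the other ortho carbon C3' bears oxygen and that the para carbon C1' bears C3: an O4' 3-methylbut-2-enyl ether can deliver its allyl unit only to C5', with inversion, which is exactly the 1,1-dimethylallyl group. It is run at the isoflavan-4-ol oxidation level, where C4 is an sp3 oxygen-bearing carbon and C3 cannot enolise.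

## Logic of the disconnections

25 ⇒ 24. The three O–Si bonds at O7, O2' and O3' are cut last. The catechol and the ring A phenol must stay masked through the oxidation, and only a non-basic fluoride unmasking is tolerable next to the labile C3. The forward step must be fast, cold and free of base.

24 ⇒ 23. The C4 carbonyl is traced back to the C4 carbinol. C3 then sits next to an sp3 carbon in every earlier compound and is safe from heat and base. The forward oxidation has to be non-epimerising and must leave the terminal alkene alone.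

23 ⇒ 22. The O4'–CH3 bond is cut. O4' is the oxygen that must earlier carry the migrating allyl unit, so the methyl group can only come afterwards. The forward step must methylate a hindered phenol without touching the C4 carbinol or moving a silyl group.

22 ⇒ 18 (key). The bond from C5' to the quaternary carbon is cut, and the allyl unit is reattached, transposed, to O4' as its 3-methylbut-2-enyl ether. This removes the quaternary carbon and the terminal alkene from all earlier compounds and traces both to 2. The forward step needs about 180 °C, which 18 tolerates only because C4 is not a carbonyl and all other oxygens are silylated or become so in the flask.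

18 ⇒ 17. The aryl ether bond O1–C8a is cut to a primary alcohol and an aryl bromide. Ring C opens to an acyclic 1,3-diol whose two stereocentres come from one aldol. The forward C–O coupling must accept only the primary hydroxyl (the secondary one would need a four-membered ring) and must spare the aryl silyl ethers.

17 ⇒ 16. The C2 carbinol is traced back to the acyl carbon; the N–acyl bond to 9 is cut reductively in the forward sense. The forward reduction must outrun retro-aldol cleavage of the doubly benzylic aldol.

16 ⇒ 11 + 13. The C3–C4 bond is cut. This is the only bond that joins the ring B and ring A halves; its formation sets C3 (and the sacrificial C4 centre). The forward aldol must be syn-selective with 9 as the (R)-auxiliary, giving 2R,3R in 16, which becomes 3S,4R-trans after ring closure.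

13 ⇒ 12 and 11 ⇒ 8 + 9. One O–Si bond and the N–acyl bond are cut. 12 and 9 are purchasable; the acylation must not ionise the allylic aryl ether, so no acid chloride is used.

8 ⇒ 7 ⇒ 6 ⇒ 4 + 5. The benzylic carbon–carbon bond to the carboxyl carbon is cut: the acid is the one-carbon homologue of aldehyde 4, and the extra carbon (the future C2) comes from 5. The forward sequence has to pass through a brief acidic hydrolysis that the allylic ether and the silylene must survive.

4 ⇒ 3 ⇒ 1 + 2. The two O–Si bonds of the silylene and the O4'–CH2 bond are cut. 1 already has the carbon and all three oxygens of ring B in place. The forward alkylation must pick the most acidic hydroxyl (para to the formyl group); the silylene then takes the only remaining vicinal pair.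

## Other disconnections considered

Alternative 1: The cut is the C3–C4 bond of ring C together with the C2–H bond. This unfolds the pyranone to aldehyde A1, a 4-silyloxysalicylaldehyde whose phenolic oxygen carries the 2-arylvinyl group, with ring B complete. In the forward step, cationic monovalent rhodium from [Rh(cod)Cl]2, a chiral bisphosphine and AgBF4 would insert into the formyl C–H bond and add acyl and hydride across the enol ether. Reductive elimination would close ring C and give A2, which is the same compound as 24.
- In favour: ring C and C3 arise in one catalytic, fully atom-economic step, with no auxiliary and no redox adjustment at C4, and only the desilylation of step 14 would follow.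
- Against: the acyl must go to the aryl-bearing carbon (six-membered closure) and not to the oxygen-bearing carbon, which would give a five-membered benzofuranone. Decarbonylation of the acyl rhodium competes. C3 is created already α to the new ketone, in a Lewis acidic medium and next to a crowded 2'-silyloxy aryl group. The 1,1-dimethylallyl alkene must already be present and is a second ligand for rhodium.
- Comparison: on structure both plans reach 24. On mechanism the chosen plan forms C3 as a robust centre and reveals the ketone only at step 13, and the regiochemistry of its key step is enforced by the substitution pattern; here it rests on the catalyst. On step economy Alternative 1 is the better plan, and on atom economy of the key step the two are equal.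

Alternative 2: The cut is the C4–O bond of the carbonyl. The precursor is the (3S)-isoflavan A3 with C4H2, the 7-O-silyl ether and a 2',3'-cyclic carbonate. In the forward step, constant-potential anodic oxidation at carbon in wet acetonitrile with LiClO4 and 2,6-lutidine would take C4H2 through the benzylic cation and the alcohol to the ketone A4.
- In favour: C3 of A3 has no carbonyl neighbour and is robust. No C4 oxygen or sacrificial C4 stereocentre has to be built and carried. The carbonate lowers the electron density of ring B, so that ring A should be oxidised first and C4 is the position benzylic to it.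
- Against: C2 (α to O1), C3 (tertiary, benzylic to ring B), the ring B arene and the allyl group are also oxidisable. It is a four-electron process. A4 is formed in a buffered medium that can enolise C3. The carbonate can only be removed with a nucleophile or base, which is the worst reagent class for C3, whereas the chosen plan ends with acidic fluoride.
- Comparison: on shielding C3 during the build-up the two plans are equal. On structure Alternative 2 is the better plan, because it carries no C4 oxygen. On mechanism the chosen oxidation of a defined carbinol is site-specific by construction, and the anodic step depends on potential differences. On step economy Alternative 2 could be shorter by about two steps, but that gain is spent in a riskier deprotection.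

Alternative 3: The cut is the C4–H bond, read in reverse. The racemic ketone A5 would be reduced by an NADPH-dependent ketoreductase (glucose dehydrogenase and glucose for recycling, pH about 8, dimethyl sulfoxide cosolvent) only as its (3S) enantiomer, while the (3R) enantiomer racemises through the enol. The product would be the cis-(3S,4S)-carbinol A6.
- In favour: the lability of C3 is used productively and all of the racemate can be funnelled to one stereoisomer. A5 can be assembled without any stereocontrol, with the 1,1-dimethylallyl group installed early. The chirality is catalytic. The metal-catalysed counterpart, transfer hydrogenation with dynamic kinetic resolution, is an established reaction type for isoflavanones.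
- Against: A5 is a very lipophilic, triply silylated ketone with a di-ortho-substituted aryl group next to the carbonyl, so acceptance by an enzyme and solubility in aqueous buffer are open. Aryl silyl ethers are exposed to pH 8 for a long time. A6 is a carbinol, so the ketone must be regenerated afterwards.
- Comparison: A6 is the C4 epimer of 23 and would enter the chosen route at step 13, so the last two steps are the same and the plans are equal there. On step economy and use of chirality Alternative 3 is the better plan. On mechanism the chosen plan is the more predictable one, because the auxiliary-controlled aldol needs no screening and tolerates the silyl groups.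

Key step: step 11

## Route

Step 1
Reactants: 1 2,3,4-trihydroxybenzaldehyde; 2 1-bromo-3-methylbut-2-ene
Product: 3 2,3-dihydroxy-4-[(3-methylbut-2-en-1-yl)oxy]benzaldehyde
Conditions: NaHCO3 (1.2 equiv), DMF, 40 °C
Reagents that add atoms: none
Why: Williamson O-alkylation; the 4-hydroxyl (para to the formyl group, not hydrogen-bonded to it) is the most acidic, so a weak base forms only that phenoxide, and the allylic bromide alkylates it at oxygen.

Step 2
Reactants: 3 2,3-dihydroxy-4-[(3-methylbut-2-en-1-yl)oxy]benzaldehyde
Product: 4 2,2-di-tert-butyl-7-[(3-methylbut-2-en-1-yl)oxy]-1,3,2-benzodioxasilole-4-carbaldehyde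
Conditions: t-Bu2Si(OTf)2, 2,6-lutidine, CH2Cl2, 0 °C → rt
Reagents that add atoms: di-tert-butylsilyl bis(trifluoromethanesulfonate), CC(C)(C)[Si](OS(=O)(=O)C(F)(F)F)(OS(=O)(=O)C(F)(F)F)C(C)(C)C
Why: Silylene formation on the only remaining vicinal pair of hydroxyls; the two tert-butyl groups shield silicon from the bases and hydride used later.

Step 3
Reactants: 4 silylene-protected aldehyde; 5 (methoxymethyl)triphenylphosphonium chloride
Product: 6 2,2-di-tert-butyl-4-(2-methoxyethenyl)-7-[(3-methylbut-2-en-1-yl)oxy]-1,3,2-benzodioxasilole (E/Z mixture)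
Conditions: 5, KHMDS, THF, 0 °C; then 4, −78 °C → rt
Reagents that add atoms: none
Why: Wittig methoxymethylenation adds the one carbon that becomes C2; the non-stabilised ylide reacts at low temperature and the alkene geometry is irrelevant.

Step 4
Reactants: 6 methyl enol ether (E/Z mixture)
Product: 7 2-{2,2-di-tert-butyl-7-[(3-methylbut-2-en-1-yl)oxy]-1,3,2-benzodioxasilol-4-yl}acetaldehyde
Conditions: 2 M aq. HCl, THF, rt; used crude
Reagents that add atoms: water, O
Why: Acid-catalysed enol ether hydrolysis (protonation at the aryl-bearing carbon, water addition, loss of methanol); the aryl silyl ether and the allylic aryl ether are expected to outlast brief dilute acid at room temperature.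

Step 5
Reactants: 7 arylacetaldehyde
Product: 8 2-{2,2-di-tert-butyl-7-[(3-methylbut-2-en-1-yl)oxy]-1,3,2-benzodioxasilol-4-yl}acetic acid
Conditions: NaClO2, NaH2PO4, 2-methylbut-2-ene (excess), t-BuOH–H2O, 0 °C → rt
Reagents that add atoms: sodium chlorite, [Na+].[O-]Cl=O
Why: Pinnick oxidation; the large excess of 2-methylbut-2-ene takes up the hypochlorous acid before it can reach the substrate alkene or the electron-rich ring.

Step 6
Reactants: 8 arylacetic acid; 9 (R)-4-benzyl-1,3-oxazolidin-2-one
Product: 11 (R)-4-benzyl-3-(2-{2,2-di-tert-butyl-7-[(3-methylbut-2-en-1-yl)oxy]-1,3,2-benzodioxasilol-4-yl}acetyl)-1,3-oxazolidin-2-one, via mixed pivalic anhydride 10 (not isolated)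
Conditions: PivCl, Et3N, THF, −20 °C; then LiCl, 9, −20 °C → rt
Reagents that add atoms: none
Why: N-acylation of the oxazolidinone through the mixed anhydride with lithium chloride activation; no acid chloride and no hydrogen chloride are generated, which protects the allylic aryl ether.

Step 7
Reactants: 12 2-bromo-4-hydroxybenzaldehyde
Product: 13 2-bromo-4-[(triisopropylsilyl)oxy]benzaldehyde
Conditions: TIPSCl, imidazole, DMF, rt
Reagents that add atoms: chlorotriisopropylsilane, CC(C)[Si](Cl)(C(C)C)C(C)C
Why: Phenol silylation; the triisopropylsilyl ether is the aryl silyl ether most likely to last through carbonate at 100 °C and heat at 180 °C, and it still leaves with fluoride at the end.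

Step 8
Reactants: 11 N-arylacetyl oxazolidinone; 13 2-bromo-4-[(triisopropylsilyl)oxy]benzaldehyde
Product: 16 (R)-4-benzyl-3-[(2R,3R)-3-{2-bromo-4-[(triisopropylsilyl)oxy]phenyl}-2-{2,2-di-tert-butyl-7-[(3-methylbut-2-en-1-yl)oxy]-1,3,2-benzodioxasilol-4-yl}-3-hydroxypropanoyl]-1,3-oxazolidin-2-one, via boron enolate 14 (not isolated), via boron aldolate 15 (not isolated)
Conditions: n-Bu2BOTf, i-Pr2NEt, CH2Cl2, 0 °C; then 13, −78 → 0 °C; then pH 7 buffer, MeOH, 30 % H2O2, 0 °C
Reagents that add atoms: none
Why: Evans syn aldol: the (Z)-boron enolate reacts through a Zimmerman–Traxler chair with the auxiliary carbonyl turned away, and the benzyl group of the (R)-auxiliary blocks one enolate face, so the α-carbon is set as 2R (the future 3S) and the chair sets the carbinol as 3R (syn).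

Step 9
Reactants: 16 syn aldol adduct
Product: 17 (1R,2S)-1-{2-bromo-4-[(triisopropylsilyl)oxy]phenyl}-2-{2,2-di-tert-butyl-7-[(3-methylbut-2-en-1-yl)oxy]-1,3,2-benzodioxasilol-4-yl}propane-1,3-diol
Conditions: LiBH4, THF, 0 °C
Reagents that add atoms: none
Why: Reductive cleavage of the N-acyl oxazolidinone at the more electrophilic exocyclic carbonyl; the neighbouring hydroxyl becomes an alkoxyborohydride that delivers hydride internally and faster than retro-aldol cleavage, and 9 is recovered.

Step 10
Reactants: 17 bromoaryl 1,3-diol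
Product: 18 (3S,4R)-3-{2,2-di-tert-butyl-7-[(3-methylbut-2-en-1-yl)oxy]-1,3,2-benzodioxasilol-4-yl}-7-[(triisopropylsilyl)oxy]chroman-4-ol
Conditions: CuI (10 mol %), 3,4,7,8-tetramethyl-1,10-phenanthroline (20 mol %), Cs2CO3, toluene, 100 °C
Reagents that add atoms: none
Why: Intramolecular Ullmann-type C–O coupling: only the primary alkoxide can reach C8a through a six-membered ring (the secondary one would need a four-membered ring), copper is preferred to palladium because a free benzylic alkoxide on palladium tends to lose β-hydride, and folding the chain into the ring turns the syn aldol relationship into 3,4-trans.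

Step 11
Reactants: 18 (3S,4R)-trans-isoflavan-4-ol with the 4'-O-(3-methylbut-2-enyl) ether
Product: 22 (3S,4R)-3-[2,2-di-tert-butyl-7-hydroxy-6-(2-methylbut-3-en-2-yl)-1,3,2-benzodioxasilol-4-yl]-7-[(triisopropylsilyl)oxy]chroman-4-ol, via 4-O-trimethylsilyl ether 19 (not isolated), via ortho-dienone 20 (not isolated), via bis(trimethylsilyl) ether 21 (not isolated)
Conditions: BSA (5 equiv), PhNEt2, 60 °C, then 180 °C (sealed tube, argon); then THF, 1 M aq. citric acid, rt
Reagents that add atoms: none
Why: BSA first converts the C4 hydroxyl into its trimethylsilyl ether 19, so that no free carbinol is exposed to the heat. At about 180 °C the aryl 3-methylbut-2-enyl ether reorganises by a concerted, suprafacial [3,3]-sigmatropic shift through a chair-like six-membered transition state: the O4'–CH2 bond breaks while the dimethyl-substituted allyl terminus bonds to C5', giving the cyclohexa-2,4-dienone 20 with the allyl unit inverted. A proton shift from C5' to oxygen restores the aromatic ring, and the new 4'-phenol is silylated at once to 21, which takes away the free hydroxyl needed for the ene-type abnormal rearrangement and for ring closure onto the new alkene; aqueous citric acid then cleaves both trimethylsilyl ethers. The closest known reaction type is the thermal ortho-Claisen rearrangement of aryl prenyl ethers to ortho-(1,1-dimethylallyl)phenols in a dialkylaniline with a silylating trap. No ring is closed and no stereocentre remains from the step, because the sp3 centre at C5' of 20 is lost on aromatisation and the new quaternary carbon bears two methyl groups. The selectivity needed is ortho delivery to C5' with allyl inversion: C3' carries oxygen and C1' (para) carries C3, so a shift to either gives a dienone that cannot aromatise and can only return, and the concerted mechanism fixes the inversion. C3 and C4 are spectators, because C4 is an sp3 silyloxy carbon that leaves C3 without an enolisable neighbour, and the aryl silyl ethers are inert in the basic, aprotic melt.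

Step 12
Reactants: 22 4'-phenol
Product: 23 (3S,4R)-3-[2,2-di-tert-butyl-7-methoxy-6-(2-methylbut-3-en-2-yl)-1,3,2-benzodioxasilol-4-yl]-7-[(triisopropylsilyl)oxy]chroman-4-ol
Conditions: MeI, K2CO3, acetone, 56 °C
Reagents that add atoms: iodomethane, CI
Why: Williamson methylation of the phenoxide; carbonate deprotonates the phenol but not the C4 carbinol, and the silylene cannot shift to O4' because its silicon is held in the ring plane on the far side of O3'.

Step 13
Reactants: 23 methylated isoflavan-4-ol
Product: 24 (3S)-3-[2,2-di-tert-butyl-7-methoxy-6-(2-methylbut-3-en-2-yl)-1,3,2-benzodioxasilol-4-yl]-7-[(triisopropylsilyl)oxy]chroman-4-one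
Conditions: Dess–Martin periodinane, CH2Cl2, 0 °C; cold aq. Na2S2O3–NaHCO3 work-up
Reagents that add atoms: none
Why: Dess–Martin oxidation of the secondary benzylic carbinol under base-free, cold conditions; C3 is not touched by the ligand-exchange and elimination steps at iodine, and all phenols are still silylated, so the catechol cannot be oxidised.

Step 14
Reactants: 24 silyl-protected (3S)-isoflavanone
Product: 25 (3S)-3-[2,3-dihydroxy-4-methoxy-5-(2-methylbut-3-en-2-yl)phenyl]-7-hydroxy-2,3-dihydro-4H-chromen-4-one (CNP0134633.1)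
Conditions: HF·pyridine, pyridine, THF, 0 °C → rt
Reagents that add atoms: none
Why: Fluoride-driven cleavage of the aryl triisopropylsilyl ether and of the di-tert-butylsilylene in a weakly acidic, buffered medium that has no base able to enolise C3 and no acid strong enough to cyclodehydrate the 2'-hydroxy ketone or protonate the alkene.

## Compound list

1 | 2,3,4-trihydroxybenzaldehyde | O=Cc1ccc(O)c(O)c1O | starting material
2 | 1-bromo-3-methylbut-2-ene | CC(C)=CCBr | starting material
3 | 2,3-dihydroxy-4-[(3-methylbut-2-en-1-yl)oxy]benzaldehyde | O=Cc1ccc(OCC=C(C)C)c(O)c1O | intermediate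
4 | 2,2-di-tert-butyl-7-[(3-methylbut-2-en-1-yl)oxy]-1,3,2-benzodioxasilole-4-carbaldehyde | O=Cc1ccc(OCC=C(C)C)c2O[Si](C(C)(C)C)(C(C)(C)C)Oc12 | intermediate
5 | (methoxymethyl)triphenylphosphonium chloride | COC[P+](c1ccccc1)(c1ccccc1)c1ccccc1.[Cl-] | starting material
6 | 2,2-di-tert-butyl-4-(2-methoxyethenyl)-7-[(3-methylbut-2-en-1-yl)oxy]-1,3,2-benzodioxasilole (E/Z mixture) | COC=Cc1ccc(OCC=C(C)C)c2O[Si](C(C)(C)C)(C(C)(C)C)Oc12 | intermediate
7 | 2-{2,2-di-tert-butyl-7-[(3-methylbut-2-en-1-yl)oxy]-1,3,2-benzodioxasilol-4-yl}acetaldehyde | O=CCc1ccc(OCC=C(C)C)c2O[Si](C(C)(C)C)(C(C)(C)C)Oc12 | intermediate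
8 | 2-{2,2-di-tert-butyl-7-[(3-methylbut-2-en-1-yl)oxy]-1,3,2-benzodioxasilol-4-yl}acetic acid | OC(=O)Cc1ccc(OCC=C(C)C)c2O[Si](C(C)(C)C)(C(C)(C)C)Oc12 | intermediate
9 | (R)-4-benzyl-1,3-oxazolidin-2-one | O=C1N[C@H](Cc2ccccc2)CO1 | starting material
10 | mixed anhydride of 8 with pivalic acid | CC(C)(C)C(=O)OC(=O)Cc1ccc(OCC=C(C)C)c2O[Si](C(C)(C)C)(C(C)(C)C)Oc12 | intermediate (not isolated)
11 | (R)-4-benzyl-3-(2-{2,2-di-tert-butyl-7-[(3-methylbut-2-en-1-yl)oxy]-1,3,2-benzodioxasilol-4-yl}acetyl)-1,3-oxazolidin-2-one | O=C(Cc1ccc(OCC=C(C)C)c2O[Si](C(C)(C)C)(C(C)(C)C)Oc12)N1C(=O)OC[C@H]1Cc1ccccc1 | intermediate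
12 | 2-bromo-4-hydroxybenzaldehyde | O=Cc1ccc(O)cc1Br | starting material
13 | 2-bromo-4-[(triisopropylsilyl)oxy]benzaldehyde | O=Cc1ccc(O[Si](C(C)C)(C(C)C)C(C)C)cc1Br | intermediate
14 | (Z)-di-n-butylboron enolate of 11 | CCCCB(CCCC)O/C(=C\c1ccc(OCC=C(C)C)c2O[Si](C(C)(C)C)(C(C)(C)C)Oc12)N1C(=O)OC[C@H]1Cc1ccccc1 | intermediate (not isolated)
15 | di-n-butylboron aldolate of 16 | O=C([C@H](c1ccc(OCC=C(C)C)c2O[Si](C(C)(C)C)(C(C)(C)C)Oc12)[C@@H](OB(CCCC)CCCC)c1ccc(O[Si](C(C)C)(C(C)C)C(C)C)cc1Br)N1C(=O)OC[C@H]1Cc1ccccc1 | intermediate (not isolated)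
16 | (R)-4-benzyl-3-[(2R,3R)-3-{2-bromo-4-[(triisopropylsilyl)oxy]phenyl}-2-{2,2-di-tert-butyl-7-[(3-methylbut-2-en-1-yl)oxy]-1,3,2-benzodioxasilol-4-yl}-3-hydroxypropanoyl]-1,3-oxazolidin-2-one (syn aldol) | O=C([C@H](c1ccc(OCC=C(C)C)c2O[Si](C(C)(C)C)(C(C)(C)C)Oc12)[C@@H](O)c1ccc(O[Si](C(C)C)(C(C)C)C(C)C)cc1Br)N1C(=O)OC[C@H]1Cc1ccccc1 | intermediate
17 | (1R,2S)-1-{2-bromo-4-[(triisopropylsilyl)oxy]phenyl}-2-{2,2-di-tert-butyl-7-[(3-methylbut-2-en-1-yl)oxy]-1,3,2-benzodioxasilol-4-yl}propane-1,3-diol | OC[C@H](c1ccc(OCC=C(C)C)c2O[Si](C(C)(C)C)(C(C)(C)C)Oc12)[C@@H](O)c1ccc(O[Si](C(C)C)(C(C)C)C(C)C)cc1Br | intermediate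
18 | (3S,4R)-3-{2,2-di-tert-butyl-7-[(3-methylbut-2-en-1-yl)oxy]-1,3,2-benzodioxasilol-4-yl}-7-[(triisopropylsilyl)oxy]chroman-4-ol (trans-isoflavan-4-ol; 4'-O-prenyl, 2',3'-O-di-tert-butylsilylene, 7-O-triisopropylsilyl) | CC(C)=CCOc1ccc([C@H]2COc3cc(O[Si](C(C)C)(C(C)C)C(C)C)ccc3[C@@H]2O)c2O[Si](C(C)(C)C)(C(C)(C)C)Oc12 | intermediate (substrate of the key step)
19 | 4-O-trimethylsilyl ether of 18 | CC(C)=CCOc1ccc([C@H]2COc3cc(O[Si](C(C)C)(C(C)C)C(C)C)ccc3[C@@H]2O[Si](C)(C)C)c2O[Si](C(C)(C)C)(C(C)(C)C)Oc12 | intermediate (not isolated)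
20 | ortho-dienone from 19: ring B as cyclohexa-2,4-dien-1-one with C4'=O and sp3 C5' bearing H and the 2-methylbut-3-en-2-yl group (C5' epimers) | O=C1C(C(C)(C)C=C)C=C([C@H]2COc3cc(O[Si](C(C)C)(C(C)C)C(C)C)ccc3[C@@H]2O[Si](C)(C)C)C2=C1O[Si](C(C)(C)C)(C(C)(C)C)O2 | intermediate (not isolated)
21 | 4,4'-bis-O-trimethylsilyl ether of 22 | C=CC(C)(C)c1cc([C@H]2COc3cc(O[Si](C(C)C)(C(C)C)C(C)C)ccc3[C@@H]2O[Si](C)(C)C)c2O[Si](C(C)(C)C)(C(C)(C)C)Oc2c1O[Si](C)(C)C | intermediate (not isolated)
22 | (3S,4R)-3-[2,2-di-tert-butyl-7-hydroxy-6-(2-methylbut-3-en-2-yl)-1,3,2-benzodioxasilol-4-yl]-7-[(triisopropylsilyl)oxy]chroman-4-ol (5'-(1,1-dimethylallyl), free 4'-OH) | C=CC(C)(C)c1cc([C@H]2COc3cc(O[Si](C(C)C)(C(C)C)C(C)C)ccc3[C@@H]2O)c2O[Si](C(C)(C)C)(C(C)(C)C)Oc2c1O | intermediate (product of the key step)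
23 | (3S,4R)-3-[2,2-di-tert-butyl-7-methoxy-6-(2-methylbut-3-en-2-yl)-1,3,2-benzodioxasilol-4-yl]-7-[(triisopropylsilyl)oxy]chroman-4-ol | C=CC(C)(C)c1cc([C@H]2COc3cc(O[Si](C(C)C)(C(C)C)C(C)C)ccc3[C@@H]2O)c2O[Si](C(C)(C)C)(C(C)(C)C)Oc2c1OC | intermediate
24 | (3S)-3-[2,2-di-tert-butyl-7-methoxy-6-(2-methylbut-3-en-2-yl)-1,3,2-benzodioxasilol-4-yl]-7-[(triisopropylsilyl)oxy]chroman-4-one | C=CC(C)(C)c1cc([C@H]2COc3cc(O[Si](C(C)C)(C(C)C)C(C)C)ccc3C2=O)c2O[Si](C(C)(C)C)(C(C)(C)C)Oc2c1OC | intermediate
25 | (3S)-3-[2,3-dihydroxy-4-methoxy-5-(2-methylbut-3-en-2-yl)phenyl]-7-hydroxy-2,3-dihydro-4H-chromen-4-one (CNP0134633.1) | C=CC(C)(C)c1cc([C@H]2COc3cc(O)ccc3C2=O)c(O)c(O)c1OC | target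

## Step count and least certain steps

Total step count: 14. Longest linear sequence: 13 steps (steps 1–6 and 8–14; step 7 is a one-step side branch).

Step 11 (key step). The most likely failure is thermal fragmentation of the O4'–CH2 bond, with loss of the allyl unit as isoprene and return of the 4'-phenol. It competes because the transition state has to build a quaternary carbon between two ortho neighbours. If silylation of the new phenol lags, the ene-type follow-up rearrangement opens as well, and long heating can cost silyl groups. The fallback moves the same rearrangement to the smallest aryl ether of the route, before any stereocentre exists; it sets out from 4 and comes back at 23. Compound 4 is heated with BSA in N,N-diethylaniline at 180 °C and worked up with aqueous citric acid to give 2,2-di-tert-butyl-7-hydroxy-6-(2-methylbut-3-en-2-yl)-1,3,2-benzodioxasilole-4-carbaldehyde F1. MeI and K2CO3 give the 7-methoxy aldehyde F2. The ylide from 5 gives the methyl enol ether F3, dilute acid the arylacetaldehyde F4, and Pinnick oxidation the arylacetic acid F5. Acylation of 9 through the pivalic mixed anhydride gives the imide F6. The boron aldol with 13 gives the (2R,3R)-syn adduct F7, and LiBH4 the (1R,2S)-diol F8. The CuI ring closure of step 10 applied to F8 delivers 23. The price is that the terminal alkene then has to pass through the Pinnick oxidation and the peroxide work-up of the aldol.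

Step 1. The most likely failure is erosion of site selectivity: a second alkylation at O3, or C-alkylation of the electron-rich phenoxide, because the three hydroxyls differ only in acidity. The fallback fixes the oxygen pattern by construction; it sets out from 2 and comes back at 4. Pyrogallol F9 is bridged with t-Bu2Si(OTf)2 and 2,6-lutidine, which can only span two adjacent oxygens, to give 2,2-di-tert-butyl-1,3,2-benzodioxasilol-4-ol F10. N-Bromosuccinimide in acetonitrile at −20 °C brominates para to the free hydroxyl to give 7-bromo-2,2-di-tert-butyl-1,3,2-benzodioxasilol-4-ol F11. K2CO3 and 2 in acetone give 4-bromo-2,2-di-tert-butyl-7-[(3-methylbut-2-en-1-yl)oxy]-1,3,2-benzodioxasilole F12. Bromine–lithium exchange with n-BuLi in THF at −78 °C and a DMF quench give 4.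

Step 4. The most likely failure is acid-induced loss of the allylic aryl ether, by ionisation to the 3-methylbut-2-enyl cation, together with self-condensation of the arylacetaldehyde before hydrolysis of the styrene-type enol ether is complete. The fallback avoids both the acid and the aldehyde; it sets out from 4 and comes back at 8. Methylenation of 4 with the ylide from methyltriphenylphosphonium bromide and KHMDS gives 2,2-di-tert-butyl-4-ethenyl-7-[(3-methylbut-2-en-1-yl)oxy]-1,3,2-benzodioxasilole F13. 9-Borabicyclo[3.3.1]nonane hydroborates the monosubstituted alkene far faster than the trisubstituted one, and oxidation with NaBO3·4H2O gives 2-{2,2-di-tert-butyl-7-[(3-methylbut-2-en-1-yl)oxy]-1,3,2-benzodioxasilol-4-yl}ethanol F14. TEMPO (catalytic) with PhI(OAc)2 in MeCN–H2O oxidises F14 to 8.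

Step 10. The most likely failure is slow oxidative addition of copper into the electron-rich, ortho-substituted aryl bromide; prolonged heating with carbonate would then erode the aryl silyl ethers or let the free benzylic alkoxide interfere. The fallback masks the secondary carbinol and changes the metal; it sets out from 16 and comes back at 18, and it also bypasses the unprotected reduction of step 9. TESOTf and 2,6-lutidine at −78 °C give the 3-O-triethylsilyl ether of the aldol adduct F15. LiBH4 gives the mono-silylated diol F16. Pd(OAc)2 with 2-(di-tert-butylphosphino)-1,1'-binaphthyl and K3PO4 in toluene at 70 °C closes the ring through a zerovalent/divalent palladium cycle to give the 4-O-triethylsilyl ether of 18, F17. AcOH–THF–H2O at rt removes the triethylsilyl group to give 18.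

## Further compounds

F1 | step 11 | 2,2-di-tert-butyl-7-hydroxy-6-(2-methylbut-3-en-2-yl)-1,3,2-benzodioxasilole-4-carbaldehyde | O=Cc1cc(C(C)(C)C=C)c(O)c2O[Si](C(C)(C)C)(C(C)(C)C)Oc12
F2 | step 11 | 2,2-di-tert-butyl-7-methoxy-6-(2-methylbut-3-en-2-yl)-1,3,2-benzodioxasilole-4-carbaldehyde | O=Cc1cc(C(C)(C)C=C)c(OC)c2O[Si](C(C)(C)C)(C(C)(C)C)Oc12
F3 | step 11 | 2,2-di-tert-butyl-7-methoxy-4-(2-methoxyethenyl)-6-(2-methylbut-3-en-2-yl)-1,3,2-benzodioxasilole (E/Z mixture) | COC=Cc1cc(C(C)(C)C=C)c(OC)c2O[Si](C(C)(C)C)(C(C)(C)C)Oc12
F4 | step 11 | 2-[2,2-di-tert-butyl-7-methoxy-6-(2-methylbut-3-en-2-yl)-1,3,2-benzodioxasilol-4-yl]acetaldehyde | O=CCc1cc(C(C)(C)C=C)c(OC)c2O[Si](C(C)(C)C)(C(C)(C)C)Oc12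
F5 | step 11 | 2-[2,2-di-tert-butyl-7-methoxy-6-(2-methylbut-3-en-2-yl)-1,3,2-benzodioxasilol-4-yl]acetic acid | OC(=O)Cc1cc(C(C)(C)C=C)c(OC)c2O[Si](C(C)(C)C)(C(C)(C)C)Oc12
F6 | step 11 | (R)-4-benzyl-3-{2-[2,2-di-tert-butyl-7-methoxy-6-(2-methylbut-3-en-2-yl)-1,3,2-benzodioxasilol-4-yl]acetyl}-1,3-oxazolidin-2-one | O=C(Cc1cc(C(C)(C)C=C)c(OC)c2O[Si](C(C)(C)C)(C(C)(C)C)Oc12)N1C(=O)OC[C@H]1Cc1ccccc1
F7 | step 11 | (R)-4-benzyl-3-[(2R,3R)-3-{2-bromo-4-[(triisopropylsilyl)oxy]phenyl}-2-[2,2-di-tert-butyl-7-methoxy-6-(2-methylbut-3-en-2-yl)-1,3,2-benzodioxasilol-4-yl]-3-hydroxypropanoyl]-1,3-oxazolidin-2-one | O=C([C@H](c1cc(C(C)(C)C=C)c(OC)c2O[Si](C(C)(C)C)(C(C)(C)C)Oc12)[C@@H](O)c1ccc(O[Si](C(C)C)(C(C)C)C(C)C)cc1Br)N1C(=O)OC[C@H]1Cc1ccccc1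
F8 | step 11 | (1R,2S)-1-{2-bromo-4-[(triisopropylsilyl)oxy]phenyl}-2-[2,2-di-tert-butyl-7-methoxy-6-(2-methylbut-3-en-2-yl)-1,3,2-benzodioxasilol-4-yl]propane-1,3-diol | OC[C@H](c1cc(C(C)(C)C=C)c(OC)c2O[Si](C(C)(C)C)(C(C)(C)C)Oc12)[C@@H](O)c1ccc(O[Si](C(C)C)(C(C)C)C(C)C)cc1Br
F9 | step 1 | pyrogallol (benzene-1,2,3-triol, purchased) | Oc1cccc(O)c1O
F10 | step 1 | 2,2-di-tert-butyl-1,3,2-benzodioxasilol-4-ol | Oc1cccc2O[Si](C(C)(C)C)(C(C)(C)C)Oc12
F11 | step 1 | 7-bromo-2,2-di-tert-butyl-1,3,2-benzodioxasilol-4-ol | Oc1ccc(Br)c2O[Si](C(C)(C)C)(C(C)(C)C)Oc12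
F12 | step 1 | 4-bromo-2,2-di-tert-butyl-7-[(3-methylbut-2-en-1-yl)oxy]-1,3,2-benzodioxasilole | CC(C)=CCOc1ccc(Br)c2O[Si](C(C)(C)C)(C(C)(C)C)Oc12
F13 | step 4 | 2,2-di-tert-butyl-4-ethenyl-7-[(3-methylbut-2-en-1-yl)oxy]-1,3,2-benzodioxasilole | C=Cc1ccc(OCC=C(C)C)c2O[Si](C(C)(C)C)(C(C)(C)C)Oc12
F14 | step 4 | 2-{2,2-di-tert-butyl-7-[(3-methylbut-2-en-1-yl)oxy]-1,3,2-benzodioxasilol-4-yl}ethanol | OCCc1ccc(OCC=C(C)C)c2O[Si](C(C)(C)C)(C(C)(C)C)Oc12
F15 | step 10 | (R)-4-benzyl-3-[(2R,3R)-3-{2-bromo-4-[(triisopropylsilyl)oxy]phenyl}-2-{2,2-di-tert-butyl-7-[(3-methylbut-2-en-1-yl)oxy]-1,3,2-benzodioxasilol-4-yl}-3-[(triethylsilyl)oxy]propanoyl]-1,3-oxazolidin-2-one | O=C([C@H](c1ccc(OCC=C(C)C)c2O[Si](C(C)(C)C)(C(C)(C)C)Oc12)[C@@H](O[Si](CC)(CC)CC)c1ccc(O[Si](C(C)C)(C(C)C)C(C)C)cc1Br)N1C(=O)OC[C@H]1Cc1ccccc1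
F16 | step 10 | (2S,3R)-3-{2-bromo-4-[(triisopropylsilyl)oxy]phenyl}-2-{2,2-di-tert-butyl-7-[(3-methylbut-2-en-1-yl)oxy]-1,3,2-benzodioxasilol-4-yl}-3-[(triethylsilyl)oxy]propan-1-ol | OC[C@H](c1ccc(OCC=C(C)C)c2O[Si](C(C)(C)C)(C(C)(C)C)Oc12)[C@@H](O[Si](CC)(CC)CC)c1ccc(O[Si](C(C)C)(C(C)C)C(C)C)cc1Br
F17 | step 10 | (3S,4R)-3-{2,2-di-tert-butyl-7-[(3-methylbut-2-en-1-yl)oxy]-1,3,2-benzodioxasilol-4-yl}-4-[(triethylsilyl)oxy]-7-[(triisopropylsilyl)oxy]chromane | CC(C)=CCOc1ccc([C@H]2COc3cc(O[Si](C(C)C)(C(C)C)C(C)C)ccc3[C@@H]2O[Si](CC)(CC)CC)c2O[Si](C(C)(C)C)(C(C)(C)C)Oc12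
A1 | alternative 1 | 2-({2-[2,2-di-tert-butyl-7-methoxy-6-(2-methylbut-3-en-2-yl)-1,3,2-benzodioxasilol-4-yl]ethenyl}oxy)-4-[(triisopropylsilyl)oxy]benzaldehyde | O=Cc1ccc(O[Si](C(C)C)(C(C)C)C(C)C)cc1OC=Cc1cc(C(C)(C)C=C)c(OC)c2O[Si](C(C)(C)C)(C(C)(C)C)Oc12
A2 | alternative 1 | (3S)-3-[2,2-di-tert-butyl-7-methoxy-6-(2-methylbut-3-en-2-yl)-1,3,2-benzodioxasilol-4-yl]-7-[(triisopropylsilyl)oxy]chroman-4-one (identical with 24) | C=CC(C)(C)c1cc([C@H]2COc3cc(O[Si](C(C)C)(C(C)C)C(C)C)ccc3C2=O)c2O[Si](C(C)(C)C)(C(C)(C)C)Oc2c1OC
A3 | alternative 2 | (3S)-isoflavan with C4H2, 7-O-triisopropylsilyl, 2',3'-O-cyclic carbonate, 4'-OMe and 5'-(1,1-dimethylallyl) | C=CC(C)(C)c1cc([C@H]2COc3cc(O[Si](C(C)C)(C(C)C)C(C)C)ccc3C2)c2OC(=O)Oc2c1OC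
A4 | alternative 2 | (3S)-isoflavanone, 7-O-triisopropylsilyl, 2',3'-O-cyclic carbonate | C=CC(C)(C)c1cc([C@H]2COc3cc(O[Si](C(C)C)(C(C)C)C(C)C)ccc3C2=O)c2OC(=O)Oc2c1OC
A5 | alternative 3 | racemic 3-[2,2-di-tert-butyl-7-methoxy-6-(2-methylbut-3-en-2-yl)-1,3,2-benzodioxasilol-4-yl]-7-[(triisopropylsilyl)oxy]chroman-4-one | C=CC(C)(C)c1cc(C2COc3cc(O[Si](C(C)C)(C(C)C)C(C)C)ccc3C2=O)c2O[Si](C(C)(C)C)(C(C)(C)C)Oc2c1OC
A6 | alternative 3 | cis-(3S,4S)-3-[2,2-di-tert-butyl-7-methoxy-6-(2-methylbut-3-en-2-yl)-1,3,2-benzodioxasilol-4-yl]-7-[(triisopropylsilyl)oxy]chroman-4-ol | C=CC(C)(C)c1cc([C@H]2COc3cc(O[Si](C(C)C)(C(C)C)C(C)C)ccc3[C@H]2O)c2O[Si](C(C)(C)C)(C(C)(C)C)Oc2c1OC
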